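## The problem

Target 22 (C30H22O16) is a linear chain of five benzene rings, lettered A to E from the 2,4,6-trihydroxyphenyl end to the 3,4,5-trihydroxyphenyl end. The rings are held together only by four diaryl ether oxygens and carry twelve free phenolic hydroxyls. There is no stereocentre, so every selectivity question is one of regiochemistry: which oxygen sits on which carbon, and which oxygen is arylated. Three of the ethers (A–O–B, C–O–D, D–O–E) join a carbon flanked by two oxygens to a carbon flanked by two hydrogens, so each can come from a hindered phenoxide and an unhindered, activated aryl electrophile. Ring C is the exception. It is unsymmetrical, its ether oxygens sit on adjacent carbons C1 (to ring B) and C2 (to ring D), and no activating group that the target could retain can be placed ortho or para to C1, so the B–O–C bond cannot be made by aromatic substitution on ring C. The free polyphenol and every intermediate with a free hydroquinone are oxidised by air, most readily in base. The hydroxyls therefore stay masked as alkyl ethers until the last step, and that cleavage must leave the diaryl ether bonds alone. The enabling feature is that C2–O and C5–O of ring C are para to each other, with the ring B ether at C1 and a further oxygen at C3 on either side of C2. This is the hydroquinone pattern that a 3-aryloxy-4-(1-alkoxyvinyl)-4-hydroxycyclobutenone gives on heating, so the B–O–C ether can be made on a four-membered vinylogous acid chloride before ring C exists.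

## Retrosynthesis

**Unmasking.** Target 22 is traced back to the fully alkylated pentamer 21 by cutting twelve O–alkyl bonds (eleven methyl, one ethyl). Methyl ethers are chosen over benzyl ethers because the building blocks 1, 2 and 20 are then purchasable as such. The forward reaction must cleave every alkyl aryl ether and no diaryl ether; a boron tribromide cleavage meets this, since only sp3 carbon is attacked.

**Ring E.** In 21 the bond between C1 of ring E and the ether oxygen is cut, giving four-ring phenol 19 and 5-iodo-1,2,3-trimethoxybenzene 20. The alternative of attaching a pre-assembled two-ring electrophile to ring C would need a separate multi-step synthesis of that electrophile. Cutting here keeps the end ring as a one-step addition of a purchasable iodide. The forward reaction is a copper-catalysed arylation of a phenol flanked by two methoxy groups.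

**Ring D.** Phenol 19 is traced through formate 18 to aldehyde 17, and 17 is cut at the bond between C1 of ring D and the oxygen on C2 of ring C, giving phenol 16 and fluoroaldehyde 2. The hindered oxygen of ring C is the nucleophile and attacks an unhindered carbon para to a formyl group; the formyl group is then turned into the hindered hydroxyl of ring D. The two methoxy groups of 2 become the two hydroxyls of ring D. The forward reactions are an SNAr displacement and a Baeyer–Villiger oxidation with aryl migration.

**Differentiating the two hydroxyls of ring C.** Phenol 16 comes from hydroquinone 15 by cutting the O–CH3 bond at C5. The two hydroxyls of 15 differ strongly: the one at C5 has two hydrogen neighbours and two meta oxygens, while the one at C2 is buried between an aryloxy and an ethoxy group. The forward methylation must take the exposed, more acidic one.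

**Ring C (key disconnection).** Hydroquinone 15 is cut at the C4–C5 bond of ring C and traced through cyclohexadienone 14 and dienylketene 13 to cyclobutenone 12. This removes a whole aromatic ring and leaves a four-membered ring in which the aryloxy group, the future hindered hydroxyl and the ethoxy-bearing carbon are already in sequence. Against an aromatic substitution on a preformed ring C, it sets the regiochemistry by connectivity, not by directing effects. The forward reaction needs only heat and outward rotation of the hydroxyl in the ring opening.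

**Carbinol.** Cyclobutenone 12 is cut between the carbinol carbon and the ethoxyvinyl group, giving dione 9 and 1-ethoxyvinyllithium 11, which is made from ethyl vinyl ether 10. Of the two carbonyls of 9, the one attached to the aryloxy-bearing carbon is ketone-like, and the other is a deactivated vinylogous ester. Addition at the former puts the aryloxy group next to the new carbinol, as ring C requires.

**The B–O–C ether.** Dione 9 comes from chloride 8 by replacing chlorine with hydrogen, and 8 is cut at the bond between the ring oxygen of ring B and the cyclobutene carbon, giving phenol 5 and squaric acid dichloride 7. The dichloride 7 is made from squaric acid 6. The hindered phenoxide of 5 only has to perform an acyl-type substitution here, which crowding hampers far less than an aromatic substitution.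

**Rings A and B.** Phenol 5 is traced through formate 4 to aldehyde 3, which is cut at the ether bond into 2,4,6-trimethoxyphenol 1 and fluoroaldehyde 2. This is the same SNAr and oxidation pair as for ring D, so one building block, 2, supplies both rings B and D.

## Roads not taken

**Alternative 1: nine hydroxyls stored as formyl groups.** The cut removes nine C–O bonds at once: every hydroxyl of rings A to D is traced back to a formyl group, leading to nona-aldehyde A2 with ring E as its trimethyl ether. Forward, a ninefold Dakin-type oxidation with peroxide under seleninic acid catalysis, followed by cleavage of the formates, would give A1, the target with ring E still methylated.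

- Merits: the formyl groups would activate aromatic substitution while the ethers are assembled, and rings A to D would need no protecting groups.
- Weak points:
  - The oxidation needs aryl migration, which is favoured on electron-rich rings. Each ring of A2 carries two or three formyl groups, so the first oxidations start from electron-poor arenes where hydride migration to carboxylic acids competes.
  - Nine such events must all go the right way on one molecule, while the intermediates become ever more electron-rich phenols in an oxidising medium.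
  - A2 is itself an unsolved synthesis. Its rings must be joined at carbons flanked by formyl groups, and ring C still needs two ether oxygens on adjacent carbons.
  - A1 still requires an ether cleavage on ring E.
- Comparison: in protecting-group economy this road is better than the chosen plan, which cleaves twelve ethers in step 12, and on paper it is shorter. The chosen plan sets against this that each C–O bond is made singly on an electron-rich ring (steps 2 and 10), where the outcome is predictable, and that the pattern of ring C is fixed by the connectivity of 12.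

**Alternative 2: ring D by double Claisen condensation.** The cut goes through ring D at the C2–C3 and C6–C5 bonds, leading to aryloxymalonate A4 (carrying ring E) and 3-aryloxyglutaconate A5 (carrying rings A, B and C). Forward, a base-mediated double Claisen condensation would close ring D as dihydroxy diester A3.

- Merits: both crowded ethers of ring D are in place before the ring exists, so no hindered phenol has to be arylated at this end, and the approach is convergent.
- Weak points:
  - A5 needs the three-ring phenol with the adjacent ether oxygens of ring C already installed, so the hardest part of the target is moved, not solved.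
  - A4 is the more acidic partner; once deprotonated it is a poor acyl donor, while A5 must react twice as a nucleophile.
  - The β-aryloxy enoate in A5 can lose its aryloxide by addition–elimination under alkoxide.
  - Two ester groups must be removed from A3 afterwards.
- Comparison: for the D–E end this road is more convergent and avoids the hindered copper coupling of step 11, and in that respect it is better. The chosen plan answers with an SNAr at an unhindered carbon for ring D (step 9) and, above all, with a solution for ring C, which this road leaves open.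

**Alternative 3: ring B by Danheiser benzannulation.** The cut goes through ring B at the C2–C3 and C1–C6 bonds, leading to cyclobutenone A7 and aryl ethynyl ether A8. Forward, heating would give phenol A6 by way of a vinylketene, [2+2] addition to the ynol ether, 4π ring opening and 6π closure. Ring B would form with its ether to ring A in place and its other three oxygens differentiated.

- Merits: the regiochemistry is unambiguous, the reaction forms no air-sensitive hydroquinone, and it shares the four-membered-ring logic of the chosen plan.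
- Weak points:
  - Ring B is the symmetrical, easy ring. The chosen plan reaches the equivalent two-ring phenol 5 in two steps from 1 and 2.
  - A8 is a sensitive ynol ether that needs several steps from a hindered phenol, and A7 needs its own synthesis.
  - The differentiation of oxygens in A6 is wasted, because both oxygens flanking the ether carbon of ring B end as hydroxyls.
  - Ring C with its adjacent ethers is untouched.
- Comparison: as a single reaction it is at least as reliable as step 7 and probably easier to handle. The chosen plan sets against it that the ring construction is spent on the one ring that cannot be made by substitution chemistry.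

Key step: step 7

Remarks on the chemistry: compounds 1, 2, 6, 10 and 20 are taken as purchasable. Cyclobutenone 12 is racemic; its single stereocentre is destroyed in step 7, so no enantiocontrol is attempted.

## Route

Step 1
Reactants: 1 2,4,6-trimethoxyphenol; 2 4-fluoro-2,6-dimethoxybenzaldehyde
Product: 3 2,6-dimethoxy-4-(2,4,6-trimethoxyphenoxy)benzaldehyde
Conditions: K2CO3, DMF, 100 °C, Ar
Reagents that add atoms: none
Why: Nucleophilic aromatic substitution (SNAr): the fluoride of 2 is para to the formyl group and flanked by hydrogens, so the hindered phenoxide of 1 can attack it; the methoxy groups of 2 are meta to fluorine and do not cancel the activation.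

Step 2
Reactants: 3 2,6-dimethoxy-4-(2,4,6-trimethoxyphenoxy)benzaldehyde
Product: 5 2,6-dimethoxy-4-(2,4,6-trimethoxyphenoxy)phenol, via aryl formate 4 (not isolated)
Conditions: mCPBA (1.1 equiv), CH2Cl2, 0 °C to rt; aq NaHCO3 wash; then K2CO3 (cat.), MeOH, rt
Reagents that add atoms: mCPBA, OOC(=O)c1cccc(Cl)c1
Why: Baeyer–Villiger (Dakin-type) oxidation: the aryl group flanked by two methoxy groups migrates in preference to hydride, and formate 4 is methanolysed to the phenol; peracid is limited to just over one equivalent to spare the electron-rich ring A.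

Step 3
Reactants: 6 squaric acid
Product: 7 3,4-dichlorocyclobut-3-ene-1,2-dione (squaric acid dichloride)
Conditions: (COCl)2, DMF (cat.), CH2Cl2, rt to 40 °C
Reagents that add atoms: oxalyl chloride, ClC(=O)C(Cl)=O
Why: Vilsmeier-type chlorination of the two vinylogous acid hydroxyls, the standard preparation of squaric acid dichloride; it is used fresh.

Step 4
Reactants: 5 2,6-dimethoxy-4-(2,4,6-trimethoxyphenoxy)phenol; 7 3,4-dichlorocyclobut-3-ene-1,2-dione
Product: 8 3-chloro-4-[2,6-dimethoxy-4-(2,4,6-trimethoxyphenoxy)phenoxy]cyclobut-3-ene-1,2-dione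
Conditions: NaH, THF, 0 °C; then added slowly to 7 (1.3 equiv), THF, −78 to −20 °C
Reagents that add atoms: none
Why: Acyl-type addition–elimination on a vinylogous acid chloride, which tolerates the two ortho methoxy groups of the phenoxide; after the first substitution the remaining chloride is part of a less electrophilic vinylogous ester, so inverse addition to excess 7 at low temperature should stop at the monoester.

Step 5
Reactants: 8 3-chloro-4-[2,6-dimethoxy-4-(2,4,6-trimethoxyphenoxy)phenoxy]cyclobut-3-ene-1,2-dione
Product: 9 3-[2,6-dimethoxy-4-(2,4,6-trimethoxyphenoxy)phenoxy]cyclobut-3-ene-1,2-dione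
Conditions: Bu3SnH (1.05 equiv, slow addition), Pd(PPh3)4 (3 mol %), toluene, 0 °C to rt
Reagents that add atoms: none
Why: Palladium-catalysed tin hydride reduction of a vinylogous acid chloride, analogous to the reduction of acid chlorides to aldehydes: zerovalent palladium inserts into the activated C–Cl bond, hydride is transferred from tin and reductive elimination gives the C–H bond; the aryl ester is handled dry and purified quickly.

Step 6
Reactants: 9 3-[2,6-dimethoxy-4-(2,4,6-trimethoxyphenoxy)phenoxy]cyclobut-3-ene-1,2-dione; 10 ethyl vinyl ether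
Product: 12 (±)-3-[2,6-dimethoxy-4-(2,4,6-trimethoxyphenoxy)phenoxy]-4-(1-ethoxyethenyl)-4-hydroxycyclobut-2-en-1-one, via 1-ethoxyvinyllithium 11 (not isolated)
Conditions: t-BuLi, THF, −78 to 0 °C (lithiation of 10); then 9, THF, −78 °C; aq NH4Cl at −78 °C
Reagents that add atoms: none
Why: 1,2-addition of an α-lithiated enol ether to a cyclobutenedione: the hard lithium reagent attacks the ketone-like carbonyl attached to the aryloxy-bearing carbon, the other carbonyl being a deactivated vinylogous ester; the new stereocentre is formed as a racemate and is erased in step 7, and work-up is kept neutral to spare the enol ether.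

Step 7
Reactants: 12 (±)-3-[2,6-dimethoxy-4-(2,4,6-trimethoxyphenoxy)phenoxy]-4-(1-ethoxyethenyl)-4-hydroxycyclobut-2-en-1-one
Product: 15 2-[2,6-dimethoxy-4-(2,4,6-trimethoxyphenoxy)phenoxy]-6-ethoxybenzene-1,4-diol, via dienylketene 13 (not isolated), via cyclohexadienone 14 (not isolated)
Conditions: toluene (degassed), 110 °C, Ar
Reagents that add atoms: none
Why: On heating, the cyclobutenone undergoes conrotatory 4π electrocyclic opening of the bond between the carbonyl carbon and the carbinol carbon; the hydroxyl, a lone-pair donor on the sp3 carbon, rotates outward, so the ethoxyvinyl group turns inward and dienylketene 13 forms with the vinyl group cis to the ketene. Disrotatory 6π electrocyclisation then joins the ketene carbon to the vinyl CH2 (the C4–C5 bond of ring C) and closes the six-membered carbocycle as cyclohexadienone 14, which tautomerises irreversibly to hydroquinone 15. This is the Moore rearrangement of 4-alkenyl-4-hydroxycyclobutenones derived from squaric acid, here with an enol ether as the alkenyl group. No stereocentre is formed, and the carbinol centre of 12 is lost on ring opening, so its configuration does not matter. The regiochemistry needs no choice in this step, because it is written into 12 by the aryloxy group sitting next to the carbinol carbon. The one selectivity needed is torquoselectivity, which the oxygen donor on the sp3 carbon secures; inward rotation of the hydroxyl would lead to a furanone. Air is excluded because the electron-rich hydroquinone oxidises easily, and the crude product goes straight into step 8.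

Step 8
Reactants: 15 2-[2,6-dimethoxy-4-(2,4,6-trimethoxyphenoxy)phenoxy]-6-ethoxybenzene-1,4-diol
Product: 16 2-[2,6-dimethoxy-4-(2,4,6-trimethoxyphenoxy)phenoxy]-6-ethoxy-4-methoxyphenol
Conditions: MeI (1.05 equiv), K2CO3 (1.1 equiv), acetone (degassed), 0 °C to rt, Ar
Reagents that add atoms: iodomethane, CI
Why: Williamson ether synthesis with limiting base and electrophile: the hydroxyl with two hydrogen neighbours is more acidic (two meta oxygens) and far more accessible than the hydroxyl buried between the aryloxy and ethoxy groups, so it should be methylated selectively.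

Step 9
Reactants: 16 2-[2,6-dimethoxy-4-(2,4,6-trimethoxyphenoxy)phenoxy]-6-ethoxy-4-methoxyphenol; 2 4-fluoro-2,6-dimethoxybenzaldehyde
Product: 17 4-{2-[2,6-dimethoxy-4-(2,4,6-trimethoxyphenoxy)phenoxy]-6-ethoxy-4-methoxyphenoxy}-2,6-dimethoxybenzaldehyde
Conditions: Cs2CO3, DMF, 110 °C, Ar
Reagents that add atoms: none
Why: SNAr as in step 1: the crowding lies on the phenoxide side only, and the electrophilic carbon of 2 is unhindered and para to the formyl group; the caesium phenoxide is used for higher reactivity.

Step 10
Reactants: 17 4-{2-[2,6-dimethoxy-4-(2,4,6-trimethoxyphenoxy)phenoxy]-6-ethoxy-4-methoxyphenoxy}-2,6-dimethoxybenzaldehyde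
Product: 19 4-{2-[2,6-dimethoxy-4-(2,4,6-trimethoxyphenoxy)phenoxy]-6-ethoxy-4-methoxyphenoxy}-2,6-dimethoxyphenol, via aryl formate 18 (not isolated)
Conditions: mCPBA (1.1 equiv), CH2Cl2, 0 °C to rt; aq NaHCO3 wash; then K2CO3 (cat.), MeOH, rt
Reagents that add atoms: mCPBA, OOC(=O)c1cccc(Cl)c1
Why: Baeyer–Villiger (Dakin-type) oxidation as in step 2; the di-ortho-methoxy aryl group migrates, and the aldehyde reacts faster with the peracid than the electron-rich rings do at 0 °C.

Step 11
Reactants: 19 4-{2-[2,6-dimethoxy-4-(2,4,6-trimethoxyphenoxy)phenoxy]-6-ethoxy-4-methoxyphenoxy}-2,6-dimethoxyphenol; 20 5-iodo-1,2,3-trimethoxybenzene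
Product: 21 1-[2,6-dimethoxy-4-(2,4,6-trimethoxyphenoxy)phenoxy]-2-[3,5-dimethoxy-4-(3,4,5-trimethoxyphenoxy)phenoxy]-3-ethoxy-5-methoxybenzene
Conditions: CuI (10 mol %), picolinic acid (20 mol %), K3PO4, DMSO, 100 °C, Ar; 20 in excess
Reagents that add atoms: none
Why: Ullmann diaryl ether synthesis in its ligand-accelerated form, which accepts ortho,ortho-disubstituted phenols and electron-rich aryl iodides; the iodide carbon of 20 is flanked by hydrogens.

Step 12
Reactants: 21 1-[2,6-dimethoxy-4-(2,4,6-trimethoxyphenoxy)phenoxy]-2-[3,5-dimethoxy-4-(3,4,5-trimethoxyphenoxy)phenoxy]-3-ethoxy-5-methoxybenzene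
Product: 22 2-{4-[2-[3,5-dihydroxy-4-(3,4,5-trihydroxyphenoxy)phenoxy]-3,5-dihydroxyphenoxy]-3,5-dihydroxyphenoxy}benzene-1,3,5-triol
Conditions: BBr3 (excess), CH2Cl2, −78 °C to rt, Ar; then H2O, 0 °C; work-up with degassed solvents
Reagents that add atoms: none
Why: Lewis-acid ether cleavage: boron coordinates each alkyl aryl ether oxygen and bromide removes the methyl or ethyl group by SN2 attack at sp3 carbon; the four diaryl ether bonds offer no such carbon and should remain.

## Compound list

1 | 2,4,6-trimethoxyphenol | COc1cc(OC)c(O)c(OC)c1 | starting material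
2 | 4-fluoro-2,6-dimethoxybenzaldehyde | COc1cc(F)cc(OC)c1C=O | starting material
3 | 2,6-dimethoxy-4-(2,4,6-trimethoxyphenoxy)benzaldehyde | COc1cc(OC)c(Oc2cc(OC)c(C=O)c(OC)c2)c(OC)c1 | intermediate
4 | 2,6-dimethoxy-4-(2,4,6-trimethoxyphenoxy)phenyl formate | COc1cc(OC)c(Oc2cc(OC)c(OC=O)c(OC)c2)c(OC)c1 | intermediate (not isolated)
5 | 2,6-dimethoxy-4-(2,4,6-trimethoxyphenoxy)phenol | COc1cc(OC)c(Oc2cc(OC)c(O)c(OC)c2)c(OC)c1 | intermediate
6 | squaric acid (3,4-dihydroxycyclobut-3-ene-1,2-dione) | OC1=C(O)C(=O)C1=O | starting material
7 | 3,4-dichlorocyclobut-3-ene-1,2-dione | ClC1=C(Cl)C(=O)C1=O | intermediate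
8 | 3-chloro-4-[2,6-dimethoxy-4-(2,4,6-trimethoxyphenoxy)phenoxy]cyclobut-3-ene-1,2-dione | O=C1C(=O)C(Oc2c(OC)cc(Oc3c(OC)cc(OC)cc3OC)cc2OC)=C1Cl | intermediate
9 | 3-[2,6-dimethoxy-4-(2,4,6-trimethoxyphenoxy)phenoxy]cyclobut-3-ene-1,2-dione | O=C1C=C(Oc2c(OC)cc(Oc3c(OC)cc(OC)cc3OC)cc2OC)C1=O | intermediate
10 | ethyl vinyl ether | C=COCC | starting material
11 | 1-ethoxyvinyllithium | [Li]C(=C)OCC | intermediate (not isolated)
12 | (±)-3-[2,6-dimethoxy-4-(2,4,6-trimethoxyphenoxy)phenoxy]-4-(1-ethoxyethenyl)-4-hydroxycyclobut-2-en-1-one (racemic) | CCOC(=C)C1(O)C(=O)C=C1Oc1c(OC)cc(Oc2c(OC)cc(OC)cc2OC)cc1OC | intermediate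
13 | (3Z)-3-[2,6-dimethoxy-4-(2,4,6-trimethoxyphenoxy)phenoxy]-5-ethoxy-4-hydroxyhexa-1,3,5-trien-1-one | O=C=C/C(Oc1c(OC)cc(Oc2c(OC)cc(OC)cc2OC)cc1OC)=C(\C(=C)OCC)O | intermediate (not isolated)
14 | 3-[2,6-dimethoxy-4-(2,4,6-trimethoxyphenoxy)phenoxy]-5-ethoxy-4-hydroxycyclohexa-2,4-dien-1-one | O=C1C=C(Oc2c(OC)cc(Oc3c(OC)cc(OC)cc3OC)cc2OC)C(O)=C(OCC)C1 | intermediate (not isolated)
15 | 2-[2,6-dimethoxy-4-(2,4,6-trimethoxyphenoxy)phenoxy]-6-ethoxybenzene-1,4-diol | CCOc1cc(O)cc(Oc2c(OC)cc(Oc3c(OC)cc(OC)cc3OC)cc2OC)c1O | intermediate
16 | 2-[2,6-dimethoxy-4-(2,4,6-trimethoxyphenoxy)phenoxy]-6-ethoxy-4-methoxyphenol | CCOc1cc(OC)cc(Oc2c(OC)cc(Oc3c(OC)cc(OC)cc3OC)cc2OC)c1O | intermediate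
17 | 4-{2-[2,6-dimethoxy-4-(2,4,6-trimethoxyphenoxy)phenoxy]-6-ethoxy-4-methoxyphenoxy}-2,6-dimethoxybenzaldehyde | CCOc1cc(OC)cc(Oc2c(OC)cc(Oc3c(OC)cc(OC)cc3OC)cc2OC)c1Oc1cc(OC)c(C=O)c(OC)c1 | intermediate
18 | 4-{2-[2,6-dimethoxy-4-(2,4,6-trimethoxyphenoxy)phenoxy]-6-ethoxy-4-methoxyphenoxy}-2,6-dimethoxyphenyl formate | CCOc1cc(OC)cc(Oc2c(OC)cc(Oc3c(OC)cc(OC)cc3OC)cc2OC)c1Oc1cc(OC)c(OC=O)c(OC)c1 | intermediate (not isolated)
19 | 4-{2-[2,6-dimethoxy-4-(2,4,6-trimethoxyphenoxy)phenoxy]-6-ethoxy-4-methoxyphenoxy}-2,6-dimethoxyphenol | CCOc1cc(OC)cc(Oc2c(OC)cc(Oc3c(OC)cc(OC)cc3OC)cc2OC)c1Oc1cc(OC)c(O)c(OC)c1 | intermediate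
20 | 5-iodo-1,2,3-trimethoxybenzene | COc1cc(I)cc(OC)c1OC | starting material
21 | 1-[2,6-dimethoxy-4-(2,4,6-trimethoxyphenoxy)phenoxy]-2-[3,5-dimethoxy-4-(3,4,5-trimethoxyphenoxy)phenoxy]-3-ethoxy-5-methoxybenzene | CCOc1cc(OC)cc(Oc2c(OC)cc(Oc3c(OC)cc(OC)cc3OC)cc2OC)c1Oc1cc(OC)c(Oc2cc(OC)c(OC)c(OC)c2)c(OC)c1 | intermediate
22 | 2-{4-[2-[3,5-dihydroxy-4-(3,4,5-trihydroxyphenoxy)phenoxy]-3,5-dihydroxyphenoxy]-3,5-dihydroxyphenoxy}benzene-1,3,5-triol | Oc1cc(O)c(Oc2cc(O)c(Oc3cc(O)cc(O)c3Oc3cc(O)c(Oc4cc(O)c(O)c(O)c4)c(O)c3)c(O)c2)c(O)c1 | target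

## Step count and risks

Total step count: 12. Longest linear sequence: 11 steps (steps 1, 2 and 4 to 12, from 1); step 3 is a one-step side branch from 6.

Least certain steps:

**Step 7 (key step).** The most likely failure is oxidation of the newly formed, very electron-rich hydroquinone by traces of air during thermolysis and concentration, together with partial hydrolysis of the enol ether of 12 on acidic surfaces before ring opening. Fallback: starting from 12, the thermolysis is finished by deliberate oxidation with Ag2O in the same flask, so that all ring-expanded material is collected as the stable 2-[2,6-dimethoxy-4-(2,4,6-trimethoxyphenoxy)phenoxy]-6-ethoxycyclohexa-2,5-diene-1,4-dione F1. This is purified and reduced with aqueous Na2S2O4 immediately before use, which returns to the route at 15.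

**Step 6.** The lithium reagent may be consumed by addition–elimination at the aryloxy-bearing carbon (expelling the two-ring aryloxide) or by abstraction of the ring proton of 9, in competition with 1,2-addition. Fallback: starting from 8, which has no ring proton and in which the carbonyl next to the aryloxy-bearing carbon is still the more electrophilic one, addition of 11 at −78 °C should give (±)-2-chloro-3-[2,6-dimethoxy-4-(2,4,6-trimethoxyphenoxy)phenoxy]-4-(1-ethoxyethenyl)-4-hydroxycyclobut-2-en-1-one F2. Thermolysis as in step 7 should then give 3-chloro-2-[2,6-dimethoxy-4-(2,4,6-trimethoxyphenoxy)phenoxy]-6-ethoxybenzene-1,4-diol F3, and methylation as in step 8 should give 3-chloro-2-[2,6-dimethoxy-4-(2,4,6-trimethoxyphenoxy)phenoxy]-6-ethoxy-4-methoxyphenol F4. Catalytic hydrodechlorination (Pd/C, HCO2NH4, MeOH, reflux) returns to the route at 16. This path also bypasses step 5, but displacement of the chloride by the lithium reagent is a risk of its own.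

**Step 5.** Conjugate reduction of the enedione or cleavage of the activated aryl ester may occur under the tin hydride conditions, at the cost of the two-ring phenol. Fallback: starting from 7, the reduction (Bu3SnH, 1 equiv, Pd(PPh3)4 cat.) is done first, on the cheap dichloride, to give 3-chlorocyclobut-3-ene-1,2-dione F5. Its remaining chloride is then displaced by the sodium salt of 5 at −78 °C, which returns to the route at 9.

**Step 8.** Site selectivity may be incomplete (methylation at the hindered hydroxyl or at both), and the hydroquinone monoanion may be oxidised. Fallback: starting from 12, the tertiary hydroxyl is capped (MOMCl, i-Pr2NEt, CH2Cl2) to give (±)-3-[2,6-dimethoxy-4-(2,4,6-trimethoxyphenoxy)phenoxy]-4-(1-ethoxyethenyl)-4-(methoxymethoxy)cyclobut-2-en-1-one F6. Thermolysis then gives 3-[2,6-dimethoxy-4-(2,4,6-trimethoxyphenoxy)phenoxy]-5-ethoxy-4-(methoxymethoxy)phenol F7, in which the hindered oxygen is masked by construction. Methylation (MeI, K2CO3) gives 1-[2,6-dimethoxy-4-(2,4,6-trimethoxyphenoxy)phenoxy]-3-ethoxy-5-methoxy-2-(methoxymethoxy)benzene F8, and HCl in MeOH returns to the route at 16.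

**Step 11.** C–O bond formation between the di-ortho-substituted phenoxide and the electron-rich iodide may be slow, with competing protodeiodination of 20 and copper-mediated oxidation of the phenol. Fallback: starting from 19, a third SNAr with 2 (Cs2CO3, DMF, 110 °C) gives 4-[4-{2-[2,6-dimethoxy-4-(2,4,6-trimethoxyphenoxy)phenoxy]-6-ethoxy-4-methoxyphenoxy}-2,6-dimethoxyphenoxy]-2,6-dimethoxybenzaldehyde F9. Oxidation with mCPBA gives the corresponding aryl formate F10, and methanolysis gives 4-[4-{2-[2,6-dimethoxy-4-(2,4,6-trimethoxyphenoxy)phenoxy]-6-ethoxy-4-methoxyphenoxy}-2,6-dimethoxyphenoxy]-2,6-dimethoxyphenol F11. The para oxygen of ring E thus comes from the formyl group, and BBr3 as in step 12 returns to the route at 22.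

**Step 12.** Cleavage of the twelve ethers may be incomplete (the ethyl group and the flanked methyl groups go last), and the free polyphenol may degrade oxidatively during work-up and chromatography. Fallback: starting from 21, the crude product of the BBr3 reaction is acetylated without purification (Ac2O, pyridine) to the dodecaacetate 2-{4-[2-[3,5-diacetoxy-4-(3,4,5-triacetoxyphenoxy)phenoxy]-3,5-diacetoxyphenoxy]-3,5-diacetoxyphenoxy}benzene-1,3,5-triyl triacetate F12. This is stable to air and silica, and partially alkylated material can be separated from it. Acidic methanolysis (HCl, MeOH, Ar) then returns to the route at 22.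

## Further compounds

F1 | step 7 | 2-[2,6-dimethoxy-4-(2,4,6-trimethoxyphenoxy)phenoxy]-6-ethoxycyclohexa-2,5-diene-1,4-dione | CCOC1=CC(=O)C=C(Oc2c(OC)cc(Oc3c(OC)cc(OC)cc3OC)cc2OC)C1=O
F2 | step 6 | (±)-2-chloro-3-[2,6-dimethoxy-4-(2,4,6-trimethoxyphenoxy)phenoxy]-4-(1-ethoxyethenyl)-4-hydroxycyclobut-2-en-1-one (racemic) | CCOC(=C)C1(O)C(=O)C(Cl)=C1Oc1c(OC)cc(Oc2c(OC)cc(OC)cc2OC)cc1OC
F3 | step 6 | 3-chloro-2-[2,6-dimethoxy-4-(2,4,6-trimethoxyphenoxy)phenoxy]-6-ethoxybenzene-1,4-diol | CCOc1cc(O)c(Cl)c(Oc2c(OC)cc(Oc3c(OC)cc(OC)cc3OC)cc2OC)c1O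
F4 | step 6 | 3-chloro-2-[2,6-dimethoxy-4-(2,4,6-trimethoxyphenoxy)phenoxy]-6-ethoxy-4-methoxyphenol | CCOc1cc(OC)c(Cl)c(Oc2c(OC)cc(Oc3c(OC)cc(OC)cc3OC)cc2OC)c1O
F5 | step 5 | 3-chlorocyclobut-3-ene-1,2-dione | O=C1C=C(Cl)C1=O
F6 | step 8 | (±)-3-[2,6-dimethoxy-4-(2,4,6-trimethoxyphenoxy)phenoxy]-4-(1-ethoxyethenyl)-4-(methoxymethoxy)cyclobut-2-en-1-one (racemic) | CCOC(=C)C1(OCOC)C(=O)C=C1Oc1c(OC)cc(Oc2c(OC)cc(OC)cc2OC)cc1OC
F7 | step 8 | 3-[2,6-dimethoxy-4-(2,4,6-trimethoxyphenoxy)phenoxy]-5-ethoxy-4-(methoxymethoxy)phenol | CCOc1cc(O)cc(Oc2c(OC)cc(Oc3c(OC)cc(OC)cc3OC)cc2OC)c1OCOC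
F8 | step 8 | 1-[2,6-dimethoxy-4-(2,4,6-trimethoxyphenoxy)phenoxy]-3-ethoxy-5-methoxy-2-(methoxymethoxy)benzene | CCOc1cc(OC)cc(Oc2c(OC)cc(Oc3c(OC)cc(OC)cc3OC)cc2OC)c1OCOC
F9 | step 11 | 4-[4-{2-[2,6-dimethoxy-4-(2,4,6-trimethoxyphenoxy)phenoxy]-6-ethoxy-4-methoxyphenoxy}-2,6-dimethoxyphenoxy]-2,6-dimethoxybenzaldehyde | CCOc1cc(OC)cc(Oc2c(OC)cc(Oc3c(OC)cc(OC)cc3OC)cc2OC)c1Oc1cc(OC)c(Oc2cc(OC)c(C=O)c(OC)c2)c(OC)c1
F10 | step 11 | 4-[4-{2-[2,6-dimethoxy-4-(2,4,6-trimethoxyphenoxy)phenoxy]-6-ethoxy-4-methoxyphenoxy}-2,6-dimethoxyphenoxy]-2,6-dimethoxyphenyl formate | CCOc1cc(OC)cc(Oc2c(OC)cc(Oc3c(OC)cc(OC)cc3OC)cc2OC)c1Oc1cc(OC)c(Oc2cc(OC)c(OC=O)c(OC)c2)c(OC)c1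
F11 | step 11 | 4-[4-{2-[2,6-dimethoxy-4-(2,4,6-trimethoxyphenoxy)phenoxy]-6-ethoxy-4-methoxyphenoxy}-2,6-dimethoxyphenoxy]-2,6-dimethoxyphenol | CCOc1cc(OC)cc(Oc2c(OC)cc(Oc3c(OC)cc(OC)cc3OC)cc2OC)c1Oc1cc(OC)c(Oc2cc(OC)c(O)c(OC)c2)c(OC)c1
F12 | step 12 | 2-{4-[2-[3,5-diacetoxy-4-(3,4,5-triacetoxyphenoxy)phenoxy]-3,5-diacetoxyphenoxy]-3,5-diacetoxyphenoxy}benzene-1,3,5-triyl triacetate | CC(=O)Oc1cc(OC(C)=O)c(Oc2cc(OC(C)=O)c(Oc3cc(OC(C)=O)cc(OC(C)=O)c3Oc3cc(OC(C)=O)c(Oc4cc(OC(C)=O)c(OC(C)=O)c(OC(C)=O)c4)c(OC(C)=O)c3)c(OC(C)=O)c2)c(OC(C)=O)c1
A1 | alternative 1 | 2-{4-[2-[3,5-dihydroxy-4-(3,4,5-trimethoxyphenoxy)phenoxy]-3,5-dihydroxyphenoxy]-3,5-dihydroxyphenoxy}benzene-1,3,5-triol | Oc1cc(O)c(Oc2cc(O)c(Oc3cc(O)cc(O)c3Oc3cc(O)c(Oc4cc(OC)c(OC)c(OC)c4)c(O)c3)c(O)c2)c(O)c1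
A2 | alternative 1 | 2-{4-[2-[3,5-diformyl-4-(3,4,5-trimethoxyphenoxy)phenoxy]-3,5-diformylphenoxy]-3,5-diformylphenoxy}benzene-1,3,5-tricarbaldehyde | O=Cc1cc(C=O)c(Oc2cc(C=O)c(Oc3cc(C=O)cc(C=O)c3Oc3cc(C=O)c(Oc4cc(OC)c(OC)c(OC)c4)c(C=O)c3)c(C=O)c2)c(C=O)c1
A3 | alternative 2 | dimethyl 2-{2-[2,6-dimethoxy-4-(2,4,6-trimethoxyphenoxy)phenoxy]-4,6-dimethoxyphenoxy}-4,6-dihydroxy-5-(3,4,5-trimethoxyphenoxy)benzene-1,3-dicarboxylate | COC(=O)c1c(O)c(Oc2cc(OC)c(OC)c(OC)c2)c(O)c(C(=O)OC)c1Oc1c(OC)cc(OC)cc1Oc1c(OC)cc(Oc2c(OC)cc(OC)cc2OC)cc1OC
A4 | alternative 2 | dimethyl 2-(3,4,5-trimethoxyphenoxy)propanedioate | COC(=O)C(Oc1cc(OC)c(OC)c(OC)c1)C(=O)OC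
A5 | alternative 2 | dimethyl (2E)-3-{2-[2,6-dimethoxy-4-(2,4,6-trimethoxyphenoxy)phenoxy]-4,6-dimethoxyphenoxy}pent-2-enedioate | COC(=O)C/C(Oc1c(OC)cc(OC)cc1Oc1c(OC)cc(Oc2c(OC)cc(OC)cc2OC)cc1OC)=C\C(=O)OC
A6 | alternative 3 | 2-(benzyloxy)-3-ethoxy-5-(2,4,6-trimethoxyphenoxy)phenol | CCOc1cc(Oc2c(OC)cc(OC)cc2OC)cc(O)c1OCc1ccccc1
A7 | alternative 3 | (±)-4-(benzyloxy)-3-ethoxycyclobut-2-en-1-one (racemic) | CCOC1=CC(=O)C1OCc1ccccc1
A8 | alternative 3 | 2-(ethynyloxy)-1,3,5-trimethoxybenzene | COc1cc(OC)c(OC#C)c(OC)c1
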